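**Retrosynthetic overview**

1. Target 21 is a 2,3-trans-3,4-cis flavan-3,4-diol (2R,3S,4S). The C4 hydroxyl comes last, by equatorial hydride delivery to the C4 ketone of the silylated dihydroflavonol 19, followed by desilylation.
2. The strategy rests on ring A (C4a, C5, C6, C7, C8, C8a). OMe on C5, H on C6, O on C7 and prenyl on C8 are exactly what a 4-prenyl-1,1-dimethoxy-3-silyloxybutadiene carries, so ring A is cut at C4a–C5 and C8–C8a and built by cycloaddition–aromatisation across the C5=C6 bond (future C4a=C8a) of a ring C dihydropyranone.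
3. Ring C (O1, C2, C3, C4 and that C=C) is made first and carries both stereocentres: an asymmetric hetero-Diels–Alder reaction sets C2, trans enolate hydroxylation sets C3, and C5 sulfenylation with S-oxidation gives sulfinyl enone 11.
4. Diene 16 comes from C-acylation of 1,1-dimethoxyethene with 5-methylhex-4-enoyl chloride, then Z-selective enol silylation.
5. Ring order: ring B is bought (4-hydroxybenzaldehyde), ring C is formed in step 2, ring A in step 10.

Key step: step 10

**Remarks on the chemistry**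

- (E)-1-Methoxy-3-(trimethylsilyloxy)buta-1,3-diene 3 is taken as a purchased reagent, and O3 is introduced after the ring is formed.
- The diene carries a TBS enol ether in place of a TMS enol ether. O7 then leaves the key step silylated, so the C4 ketone is not deactivated as a para-phenoxide in the hydride step.
- The sense of induction of (S)-BINOL/Ti(OiPr)4 (Si-face attack) is assigned by analogy with its additions to benzaldehyde. It would be confirmed on 5, and the (R)-ligand used if it proves opposite.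

**Route**

Step 1
Reactants: 1 4-hydroxybenzaldehyde
Product: 2 4-(tert-butyldimethylsilyloxy)benzaldehyde
Conditions: TBSCl, imidazole, DMF, 25 °C
Reagents that add atoms: tert-butyldimethylsilyl chloride, CC(C)(C)[Si](C)(C)Cl
Why: Silyl ether formation on a phenol; the acidic OH is masked so that it quenches neither the titanium catalyst nor the later enolate.

Step 2
Reactants: 2 4-(tert-butyldimethylsilyloxy)benzaldehyde; 3 (E)-1-methoxy-3-(trimethylsilyloxy)buta-1,3-diene
Product: 5 (S)-2-[4-(tert-butyldimethylsilyloxy)phenyl]-2,3-dihydro-4H-pyran-4-one, via silylated aldol adduct 4 (not isolated)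
Conditions: (S)-BINOL (20 mol %), Ti(OiPr)4 (10 mol %), 4 Å MS, Et2O, −20 °C; then CF3CO2H, CH2Cl2, 0 °C
Reagents that add atoms: none
Why: Catalytic asymmetric hetero-Diels–Alder reaction in its Mukaiyama aldol–cyclisation form; the diene CH2 terminus should add to the Si face of the aldehyde held on the BINOL titanate, which sets C2, and acid then closes ring C by oxa-Michael addition with loss of methanol.

Step 3
Reactants: 5 (S)-2-[4-(tert-butyldimethylsilyloxy)phenyl]-2,3-dihydro-4H-pyran-4-one
Product: 7 (2R,3R)-3-hydroxy-2-[4-(tert-butyldimethylsilyloxy)phenyl]-2,3-dihydro-4H-pyran-4-one, via potassium dienolate 6 (not isolated)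
Conditions: KN(SiMe3)2, THF, −78 °C; 3-phenyl-2-(phenylsulfonyl)oxaziridine, −78 °C; AcOH quench
Reagents that add atoms: 3-phenyl-2-(phenylsulfonyl)oxaziridine, O=S(=O)(c1ccccc1)N1OC1c1ccccc1
Why: Enolate hydroxylation with an N-sulfonyloxaziridine; C3 carries the only sp3 α-hydrogens, and the oxidant should approach the planar dienolate anti to the C2 aryl group, giving the 2,3-trans (expected thermodynamic, diequatorial) ketol; the C2 descriptor changes from S to R only through the priority change.

Step 4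
Reactants: 7 (2R,3R)-3-hydroxy-2-[4-(tert-butyldimethylsilyloxy)phenyl]-2,3-dihydro-4H-pyran-4-one
Product: 8 (2R,3R)-3-(tert-butyldimethylsilyloxy)-2-[4-(tert-butyldimethylsilyloxy)phenyl]-2,3-dihydro-4H-pyran-4-one
Conditions: TBSOTf, 2,6-lutidine, CH2Cl2, −78 → 0 °C
Reagents that add atoms: tert-butyldimethylsilyl triflate, CC(C)(C)[Si](C)(C)OS(=O)(=O)C(F)(F)F
Why: Silylation of a secondary α-hydroxy ketone; the weak hindered base does not enolise the ketone, so C3 is untouched.

Step 5
Reactants: 8 (2R,3R)-3-(tert-butyldimethylsilyloxy)-2-[4-(tert-butyldimethylsilyloxy)phenyl]-2,3-dihydro-4H-pyran-4-one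
Product: 10 (2R,3R)-3-(tert-butyldimethylsilyloxy)-2-[4-(tert-butyldimethylsilyloxy)phenyl]-5-(phenylthio)-2,3-dihydro-4H-pyran-4-one, via chlorosulfide adduct 9 (not isolated)
Conditions: PhSCl (freshly distilled), CH2Cl2, −78 °C; then Et3N, −78 → 0 °C
Reagents that add atoms: benzenesulfenyl chloride, ClSc1ccccc1
Why: Electrophilic sulfenylation of a β-alkoxy enone by addition–elimination; sulfur bonds to the nucleophilic enol ether carbon C5 and chloride to C6, and Et3N then removes the acidic H5 with loss of chloride to restore the enone.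

Step 6
Reactants: 10 (2R,3R)-3-(tert-butyldimethylsilyloxy)-2-[4-(tert-butyldimethylsilyloxy)phenyl]-5-(phenylthio)-2,3-dihydro-4H-pyran-4-one
Product: 11 (2R,3R)-3-(tert-butyldimethylsilyloxy)-2-[4-(tert-butyldimethylsilyloxy)phenyl]-5-(phenylsulfinyl)-2,3-dihydro-4H-pyran-4-one (both sulfur epimers)
Conditions: mCPBA (1.0 equiv), NaHCO3, CH2Cl2, −78 → −40 °C
Reagents that add atoms: 3-chloroperoxybenzoic acid, O=C(OO)c1cccc(Cl)c1
Why: Sulfide-to-sulfoxide oxidation with one equivalent of peracid; the push–pull C=C and the aryl silyl ether are inert, no prenyl alkene is present yet, and both sulfur epimers serve because sulfur is lost in step 10.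

Step 7
Reactants: 12 5-methylhex-4-enoic acid
Product: 13 5-methylhex-4-enoyl chloride
Conditions: (COCl)2, DMF (cat.), CH2Cl2, 0 → 25 °C; volatiles removed
Reagents that add atoms: oxalyl chloride, O=C(Cl)C(=O)Cl
Why: Acid chloride formation through the chloroiminium salt from DMF; the short, cold reaction spares the trisubstituted alkene from HCl.

Step 8
Reactants: 13 5-methylhex-4-enoyl chloride; 14 1,1-dimethoxyethene
Product: 15 1,1-dimethoxy-7-methylocta-1,6-dien-3-one
Conditions: 14 (2.2 equiv), Et2O, 0 → 25 °C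
Reagents that add atoms: none
Why: C-Acylation of a ketene acetal; its nucleophilic CH2 attacks the acid chloride and proton loss gives the push–pull β-keto ketene acetal, a second equivalent of 14 taking up the HCl without generating a ketene from 13.

Step 9
Reactants: 15 1,1-dimethoxy-7-methylocta-1,6-dien-3-one
Product: 16 (3Z)-3-(tert-butyldimethylsilyloxy)-1,1-dimethoxy-7-methylocta-1,3,6-triene
Conditions: TBSOTf, Et3N, Et2O, 0 °C; filtration and short-path distillation under argon
Reagents that add atoms: tert-butyldimethylsilyl triflate, CC(C)(C)[Si](C)(C)OS(=O)(=O)C(F)(F)F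
Why: Silyl enol ether formation by soft enolisation; C4 is the only enolisable position, and the Z enol ether (prenyl chain away from the ketene acetal arm) is expected as the less strained isomer, which puts the chain on the outside of the s-cis diene.

Step 10
Reactants: 11 (2R,3R)-3-(tert-butyldimethylsilyloxy)-2-[4-(tert-butyldimethylsilyloxy)phenyl]-5-(phenylsulfinyl)-2,3-dihydro-4H-pyran-4-one; 16 (3Z)-3-(tert-butyldimethylsilyloxy)-1,1-dimethoxy-7-methylocta-1,3,6-triene
Product: 19 (2R,3R)-3,7-bis(tert-butyldimethylsilyloxy)-2-[4-(tert-butyldimethylsilyloxy)phenyl]-5-methoxy-8-(3-methylbut-2-en-1-yl)chroman-4-one, via cycloadduct 17 (not isolated), via dienone ketal 18 (not isolated)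
Conditions: 16 (2 equiv), PhMe, 25 → 80 °C; then SiO2, CH2Cl2, 25 °C
Reagents that add atoms: none
Why: Proposed new method: diene 16 and sulfinyl enone 11 should combine in a normal-demand [4+2] cycloaddition (or its stepwise Mukaiyama–Michael and ring-closure equivalent, which leads to the same adduct), the prenyl-bearing terminus C4 of the diene bonding to C6 of the pyranone (future C8a) and the ketene acetal carbon C1 to C5 (future C4a); in the cis-fused adduct 17 the sulfinyl group is syn to H8a, so thermal syn-elimination of benzenesulfenic acid gives 18, and 1,4-loss of methanol from its allylic ketal aromatises ring A with the silyl ether retained on O7. The closest known reaction type is the cycloaddition–aromatisation of 1,1-dialkoxy-3-silyloxybutadienes with haloquinones and 2-sulfinyl enones, and of siloxydienes with 3-acylchromones to give xanthones; new here are the monocyclic 2,3-dihydropyran-4-one as dienophile and the 4-alkyl substituent on the diene. Ring A is closed by an intermolecular [4+2] cycloaddition that forms C4a–C5 and C8–C8a together, annulating a six-membered carbocycle onto the C5=C6 bond of ring C. No new stereocentre survives, since C4a, C8 and C8a are stereogenic only in 17 and are erased on aromatisation, while C2 and C3 are not touched under the neutral thermal conditions. The step needs regioselectivity, secured by matched polarity (the diene is most nucleophilic at C4 through its 3-silyloxy and 1,1-dimethoxy donors, the enone is electrophilic at its β-carbon C6, and the α-sulfinyl group reinforces this), and chemoselectivity for the enone C=C over the ketone and the isolated prenyl alkene, secured by the electron demand of the diene.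

Step 11
Reactants: 19 (2R,3R)-3,7-bis(tert-butyldimethylsilyloxy)-2-[4-(tert-butyldimethylsilyloxy)phenyl]-5-methoxy-8-(3-methylbut-2-en-1-yl)chroman-4-one
Product: 20 (2R,3S,4S)-3,7-bis(tert-butyldimethylsilyloxy)-2-[4-(tert-butyldimethylsilyloxy)phenyl]-5-methoxy-8-(3-methylbut-2-en-1-yl)chroman-4-ol
Conditions: LiBH(sec-Bu)3, THF, −78 → −20 °C; aq NH4Cl
Reagents that add atoms: none
Why: Diastereoselective ketone reduction with a bulky trialkylborohydride; equatorial attack on the half-chair of ring C should give the axial C4 hydroxyl cis to the equatorial 3-silyloxy group, as with 2-alkoxycyclohexanones, and the silylated O7 keeps the ketone electrophilic.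

Step 12
Reactants: 20 (2R,3S,4S)-3,7-bis(tert-butyldimethylsilyloxy)-2-[4-(tert-butyldimethylsilyloxy)phenyl]-5-methoxy-8-(3-methylbut-2-en-1-yl)chroman-4-ol
Product: 21 5-O-methyl-8-prenylafzelechin-4β-ol, (2R,3S,4S)-2-(4-hydroxyphenyl)-5-methoxy-8-(3-methylbut-2-en-1-yl)chroman-3,4,7-triol
Conditions: Bu4NF (4 equiv), AcOH (4 equiv), THF, 0 → 25 °C
Reagents that add atoms: none
Why: Fluoride cleavage of two aryl and one alkyl silyl ether; acetic acid buffering keeps the phenols protonated, so neither quinone methide formation nor ionisation of the benzylic C4–OH should scramble C2 or C4.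

**Compound list**

1 | 4-hydroxybenzaldehyde | O=Cc1ccc(O)cc1 | starting material
2 | 4-(tert-butyldimethylsilyloxy)benzaldehyde | O=Cc1ccc(O[Si](C)(C)C(C)(C)C)cc1 | intermediate
3 | (E)-1-methoxy-3-(trimethylsilyloxy)buta-1,3-diene | CO/C=C/C(=C)O[Si](C)(C)C | starting material
4 | (S,E)-5-[4-(tert-butyldimethylsilyloxy)phenyl]-1-methoxy-5-(trimethylsilyloxy)pent-1-en-3-one | CO/C=C/C(=O)C[C@H](O[Si](C)(C)C)c1ccc(O[Si](C)(C)C(C)(C)C)cc1 | intermediate
5 | (S)-2-[4-(tert-butyldimethylsilyloxy)phenyl]-2,3-dihydro-4H-pyran-4-one | O=C1C=CO[C@H](c2ccc(O[Si](C)(C)C(C)(C)C)cc2)C1 | intermediate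
6 | potassium (S)-2-[4-(tert-butyldimethylsilyloxy)phenyl]-2H-pyran-4-olate | [K+].[O-]C1=C[C@@H](c2ccc(O[Si](C)(C)C(C)(C)C)cc2)OC=C1 | intermediate
7 | (2R,3R)-3-hydroxy-2-[4-(tert-butyldimethylsilyloxy)phenyl]-2,3-dihydro-4H-pyran-4-one | O=C1C=CO[C@H](c2ccc(O[Si](C)(C)C(C)(C)C)cc2)[C@H]1O | intermediate
8 | (2R,3R)-3-(tert-butyldimethylsilyloxy)-2-[4-(tert-butyldimethylsilyloxy)phenyl]-2,3-dihydro-4H-pyran-4-one | O=C1C=CO[C@H](c2ccc(O[Si](C)(C)C(C)(C)C)cc2)[C@H]1O[Si](C)(C)C(C)(C)C | intermediate
9 | (2R,3R)-6-chloro-3-(tert-butyldimethylsilyloxy)-2-[4-(tert-butyldimethylsilyloxy)phenyl]-5-(phenylthio)tetrahydropyran-4-one (C5/C6 isomers) | O=C1C(Sc2ccccc2)C(Cl)O[C@H](c2ccc(O[Si](C)(C)C(C)(C)C)cc2)[C@H]1O[Si](C)(C)C(C)(C)C | intermediate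
10 | (2R,3R)-3-(tert-butyldimethylsilyloxy)-2-[4-(tert-butyldimethylsilyloxy)phenyl]-5-(phenylthio)-2,3-dihydro-4H-pyran-4-one | O=C1C(Sc2ccccc2)=CO[C@H](c2ccc(O[Si](C)(C)C(C)(C)C)cc2)[C@H]1O[Si](C)(C)C(C)(C)C | intermediate
11 | (2R,3R)-3-(tert-butyldimethylsilyloxy)-2-[4-(tert-butyldimethylsilyloxy)phenyl]-5-(phenylsulfinyl)-2,3-dihydro-4H-pyran-4-one (both sulfur epimers) | O=C1C(S(=O)c2ccccc2)=CO[C@H](c2ccc(O[Si](C)(C)C(C)(C)C)cc2)[C@H]1O[Si](C)(C)C(C)(C)C | intermediate
12 | 5-methylhex-4-enoic acid | CC(C)=CCCC(=O)O | starting material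
13 | 5-methylhex-4-enoyl chloride | CC(C)=CCCC(=O)Cl | intermediate
14 | 1,1-dimethoxyethene | C=C(OC)OC | starting material
15 | 1,1-dimethoxy-7-methylocta-1,6-dien-3-one | COC(OC)=CC(=O)CCC=C(C)C | intermediate
16 | (3Z)-3-(tert-butyldimethylsilyloxy)-1,1-dimethoxy-7-methylocta-1,3,6-triene | COC(OC)=C/C(O[Si](C)(C)C(C)(C)C)=C/CC=C(C)C | intermediate
17 | (2R,3R)-3,7-bis(tert-butyldimethylsilyloxy)-2-[4-(tert-butyldimethylsilyloxy)phenyl]-5,5-dimethoxy-8-(3-methylbut-2-en-1-yl)-4a-(phenylsulfinyl)-2,3,4a,5,8,8a-hexahydrochromen-4-one (cis-fused; C4a, C8, C8a and S isomers) | COC1(OC)C=C(O[Si](C)(C)C(C)(C)C)C(CC=C(C)C)C2C1(S(=O)c3ccccc3)C(=O)[C@H](O[Si](C)(C)C(C)(C)C)[C@@H](c4ccc(O[Si](C)(C)C(C)(C)C)cc4)O2 | intermediate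
18 | (2R,3R)-3,7-bis(tert-butyldimethylsilyloxy)-2-[4-(tert-butyldimethylsilyloxy)phenyl]-5,5-dimethoxy-8-(3-methylbut-2-en-1-yl)-2,3,5,8-tetrahydrochromen-4-one | COC1(OC)C=C(O[Si](C)(C)C(C)(C)C)C(CC=C(C)C)C2=C1C(=O)[C@H](O[Si](C)(C)C(C)(C)C)[C@@H](c3ccc(O[Si](C)(C)C(C)(C)C)cc3)O2 | intermediate
19 | (2R,3R)-3,7-bis(tert-butyldimethylsilyloxy)-2-[4-(tert-butyldimethylsilyloxy)phenyl]-5-methoxy-8-(3-methylbut-2-en-1-yl)chroman-4-one (3,7,4'-tris-O-TBS-5-O-methyl-8-prenylaromadendrin) | COc1cc(O[Si](C)(C)C(C)(C)C)c(CC=C(C)C)c2c1C(=O)[C@H](O[Si](C)(C)C(C)(C)C)[C@@H](c1ccc(O[Si](C)(C)C(C)(C)C)cc1)O2 | intermediate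
20 | (2R,3S,4S)-3,7-bis(tert-butyldimethylsilyloxy)-2-[4-(tert-butyldimethylsilyloxy)phenyl]-5-methoxy-8-(3-methylbut-2-en-1-yl)chroman-4-ol | COc1cc(O[Si](C)(C)C(C)(C)C)c(CC=C(C)C)c2c1[C@H](O)[C@H](O[Si](C)(C)C(C)(C)C)[C@@H](c1ccc(O[Si](C)(C)C(C)(C)C)cc1)O2 | intermediate
21 | 5-O-methyl-8-prenylafzelechin-4β-ol | COc1cc(O)c(CC=C(C)C)c2c1[C@H](O)[C@H](O)[C@@H](c1ccc(O)cc1)O2 | target

**Step count and risk**

Total steps: 12. Longest linear sequence: 9 (steps 1–6, 10–12); the diene branch is steps 7–9.

Steps most likely to fail: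

1. Step 10 (proposed new method). The cycloaddition may be slow because the ring oxygen donates into the enone. The silyl ketene acetal may be hydrolysed or may attack the sulfoxide in a Pummerer-type manner. The 7-O-silyl group may be lost in part during aromatisation. The fallback builds ring C onto a preformed ring A by known flavonoid chemistry; it sets out from 1 and comes back at 19. MOMCl/iPr2NEt converts 1 into 4-(methoxymethoxy)benzaldehyde F1. Purchased 1-(2,4-dihydroxy-6-methoxyphenyl)ethanone is C-prenylated between its two hydroxyls (prenyl bromide, aq KOH; isomers separated) to give 1-[2,4-dihydroxy-6-methoxy-3-(3-methylbut-2-en-1-yl)phenyl]ethanone F2. MOMCl/NaH then gives 1-[6-methoxy-2,4-bis(methoxymethoxy)-3-(3-methylbut-2-en-1-yl)phenyl]ethanone F3. Claisen–Schmidt condensation of F3 with F1 (KOH, EtOH) gives (E)-1-[6-methoxy-2,4-bis(methoxymethoxy)-3-(3-methylbut-2-en-1-yl)phenyl]-3-[4-(methoxymethoxy)phenyl]prop-2-en-1-one F4. Juliá–Colonna epoxidation (poly-L-leucine, urea–H2O2, DBU, THF) should give [(2R,3S)-3-[4-(methoxymethoxy)phenyl]oxiran-2-yl][6-methoxy-2,4-bis(methoxymethoxy)-3-(3-methylbut-2-en-1-yl)phenyl]methanone F5. HCl/MeOH removes the MOM groups, and the freed ortho hydroxyl opens the epoxide at the benzylic carbon with inversion to give (2R,3R)-5-O-methyl-8-prenylaromadendrin F6. TBSOTf/2,6-lutidine silylates O3, O7 and O4' to rejoin the route at 19.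

2. Step 11. Hydride delivery to the hindered, electron-rich aryl ketone may be slow or show poor facial selectivity, giving the 3,4-trans alcohol. The fallback sets out from 19 and comes back at 21. NaBH4 (MeOH/THF, 0 °C) attacks axially and should give mainly (2R,3S,4R)-3,7-bis(tert-butyldimethylsilyloxy)-2-[4-(tert-butyldimethylsilyloxy)phenyl]-5-methoxy-8-(3-methylbut-2-en-1-yl)chroman-4-ol F7. Bu4NF/AcOH then gives 5-O-methyl-8-prenylafzelechin-4α-ol F8. In dilute aqueous acetic acid the benzylic C4 hydroxyl ionises and water returns, the known trans-to-cis epimerisation of leucoanthocyanidins. Target 21 is separated from the equilibrium mixture by reversed-phase HPLC.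

3. Step 3. The dienolate may open by retro-oxa-Michael or 6π ring-opening, which would erode the C2 configuration. Attack of the oxidant on the face of the aryl group, or addition of the enolate to the sulfonylimine by-product, may also occur. The fallback sets out from 5 and comes back at 7. Mn(OAc)3·2H2O in refluxing benzene carries out the α'-acetoxylation of the enone without a free enolate; on 2-substituted dihydropyranones this gives the trans product, here (2R,3R)-3-acetoxy-2-[4-(tert-butyldimethylsilyloxy)phenyl]-2,3-dihydro-4H-pyran-4-one F9. Deacetylation with Candida antarctica lipase B (pH 7 buffer/MTBE) then gives 7.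

**Further compounds**

F1 | step 10 | 4-(methoxymethoxy)benzaldehyde | COCOc1ccc(C=O)cc1
F2 | step 10 | 1-[2,4-dihydroxy-6-methoxy-3-(3-methylbut-2-en-1-yl)phenyl]ethanone | COc1cc(O)c(CC=C(C)C)c(O)c1C(C)=O
F3 | step 10 | 1-[6-methoxy-2,4-bis(methoxymethoxy)-3-(3-methylbut-2-en-1-yl)phenyl]ethanone | COCOc1cc(OC)c(C(C)=O)c(OCOC)c1CC=C(C)C
F4 | step 10 | (E)-1-[6-methoxy-2,4-bis(methoxymethoxy)-3-(3-methylbut-2-en-1-yl)phenyl]-3-[4-(methoxymethoxy)phenyl]prop-2-en-1-one | COCOc1ccc(/C=C/C(=O)c2c(OC)cc(OCOC)c(CC=C(C)C)c2OCOC)cc1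
F5 | step 10 | [(2R,3S)-3-[4-(methoxymethoxy)phenyl]oxiran-2-yl][6-methoxy-2,4-bis(methoxymethoxy)-3-(3-methylbut-2-en-1-yl)phenyl]methanone | O=C(c1c(OC)cc(OCOC)c(CC=C(C)C)c1OCOC)[C@@H]1O[C@H]1c1ccc(OCOC)cc1
F6 | step 10 | (2R,3R)-5-O-methyl-8-prenylaromadendrin | COc1cc(O)c(CC=C(C)C)c2c1C(=O)[C@H](O)[C@@H](c1ccc(O)cc1)O2
F7 | step 11 | (2R,3S,4R)-3,7-bis(tert-butyldimethylsilyloxy)-2-[4-(tert-butyldimethylsilyloxy)phenyl]-5-methoxy-8-(3-methylbut-2-en-1-yl)chroman-4-ol | COc1cc(O[Si](C)(C)C(C)(C)C)c(CC=C(C)C)c2c1[C@@H](O)[C@H](O[Si](C)(C)C(C)(C)C)[C@@H](c1ccc(O[Si](C)(C)C(C)(C)C)cc1)O2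
F8 | step 11 | 5-O-methyl-8-prenylafzelechin-4α-ol | COc1cc(O)c(CC=C(C)C)c2c1[C@@H](O)[C@H](O)[C@@H](c1ccc(O)cc1)O2
F9 | step 3 | (2R,3R)-3-acetoxy-2-[4-(tert-butyldimethylsilyloxy)phenyl]-2,3-dihydro-4H-pyran-4-one | O=C1C=CO[C@H](c2ccc(O[Si](C)(C)C(C)(C)C)cc2)[C@H]1OC(C)=O
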